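**Retrosynthetic overview**

1. Target 24 ⇒ diol 23 (selective angeloylation at C4–OH) ⇒ enone 22 ⇒ tricyclic hydroxy enone 19 with the carbonyl still at C9 (MeLi addition, C3 isovalerate, oxidative 1,3-transposition put C9–CH3 and C11=O in place).
2. The cyclobutane (C1–C2–C8–C7) is closed last, at the C2–C8 bond: the kinetic C8 enolate of bicyclic epoxy enone 17 opens the C2–C3 epoxide at its tertiary end. What makes this possible: C8 is the α′-CH2 of the six-membered-ring ketone and sits 1,3 to C2 across the cis ring fusion C1–C7, and C2 is the tertiary carbon of an epoxide in the seven-membered ring whose oxygen remains as the C3 hydroxyl.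
3. Seven-membered ring (C1–C7) by ring-closing metathesis at C2=C3; epoxide by C4–OH-directed epoxidation; C4 carbinol by chelation-controlled vinyl addition.
4. Six-membered ring by Diels–Alder reaction of lactone 5 (lactone C=O = future C2, ring oxygen = C5 oxygen) with silyloxy diene 7; C5 stereocentre by iridium-catalysed tert-prenylation.
5. Order of ring formation: δ-lactone (temporary, opened in step 6) → six-membered ring → seven-membered ring → cyclobutane.

Key step: step 15

Remark: locants C1–C11 follow the tricyclo[5.4.0.0(2,8)]undecane numbering of the target core (cyclobutane = C1, C2, C7, C8; C2–CH3; C3–O-isovaleryl; C4–O-angeloyl; C5–OH; C6(CH3)2; C9(CH3)=C10; C11=O) and are used for the corresponding atoms of every precursor.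

Assumption: (R)-SEGPHOS is taken to deliver the S carbinol 3 in step 1; if the sense of induction is the opposite, the antipodal ligand would be used.

**Route**

Step 1
Reactants: 1 2,2-dimethoxyethanol; 2 3-methylbuta-1,2-diene
Product: 3 (S)-1,1-dimethoxy-3,3-dimethylpent-4-en-2-ol
Conditions: [Ir(cod)Cl]2 (cat.), (R)-SEGPHOS, 4-cyano-3-nitrobenzoic acid (cat.), Cs2CO3 (cat.), toluene, 60 °C
Reagents that add atoms: none
Why: Krische iridium-catalysed transfer-hydrogenative carbonyl tert-prenylation from the alcohol oxidation level; the alcohol is dehydrogenated to the aldehyde, the allene-derived prenyl-iridium adds through its γ-carbon, and the chiral iridium–SEGPHOS complex selects the aldehyde face, which sets C5.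

Step 2
Reactants: 3 (S)-1,1-dimethoxy-3,3-dimethylpent-4-en-2-ol
Product: 4 (S)-1,1-dimethoxy-3,3-dimethylpent-4-en-2-yl prop-2-enoate
Conditions: acryloyl chloride, Et3N, DMAP (cat.), CH2Cl2, 0 °C → rt
Reagents that add atoms: acryloyl chloride C=CC(=O)Cl
Why: DMAP-catalysed O-acylation of the hindered secondary alcohol; the stereocentre is not touched.

Step 3
Reactants: 4 (S)-1,1-dimethoxy-3,3-dimethylpent-4-en-2-yl prop-2-enoate
Product: 5 (S)-6-(dimethoxymethyl)-5,5-dimethyl-5,6-dihydro-2H-pyran-2-one
Conditions: second-generation Grubbs catalyst RuCl2(=CHPh)(H2IMes)(PCy3) (5 mol %), toluene, 80 °C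
Reagents that add atoms: none
Why: ring-closing metathesis of the acrylate with the vinyl group on the quaternary carbon gives the α,β-unsaturated δ-lactone; the gem-dimethyl group favours closure and ethene loss drives it.

Step 4
Reactants: 6 (E)-4-methoxybut-3-en-2-one
Product: 7 (E)-tert-butyl[(4-methoxybuta-1,3-dien-2-yl)oxy]dimethylsilane
Conditions: t-BuMe2SiOTf, Et3N, Et2O, 0 °C
Reagents that add atoms: tert-butyldimethylsilyl trifluoromethanesulfonate CC(C)(C)[Si](C)(C)OS(=O)(=O)C(F)(F)F
Why: soft enolisation and O-silylation of the methyl ketone gives the Danishefsky-type 1-methoxy-3-silyloxy diene with a robust silyl enol ether.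

Step 5
Reactants: 5 (S)-6-(dimethoxymethyl)-5,5-dimethyl-5,6-dihydro-2H-pyran-2-one; 7 (E)-tert-butyl[(4-methoxybuta-1,3-dien-2-yl)oxy]dimethylsilane
Product: 8 cis-fused Diels–Alder lactone (hexahydroisochromenone with silyl enol ether and allylic methoxy group)
Conditions: toluene, 130 °C, sealed tube, BHT (cat.)
Reagents that add atoms: none
Why: normal-demand Diels–Alder reaction in which the CH2 terminus of 7 bonds to the lactone β-carbon (future C7) and the methoxy-bearing terminus to the α-carbon (future C1); suprafacial addition to the ring alkene makes H-1 and H-7 cis, the diene should approach anti to the dimethoxymethyl group on the adjacent-but-one carbon so that C1 and C7 are set from C5, and the endo mode places the methoxy group cis to the lactone carbonyl (this centre is lost in step 10).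

Step 6
Reactants: 8 cis-fused Diels–Alder lactone
Product: 9 hydroxy Weinreb amide
Conditions: MeNHOMe·HCl, i-PrMgCl, THF, −20 → 0 °C; H2O
Reagents that add atoms: N,O-dimethylhydroxylamine hydrochloride CNOC.Cl
Why: aminolysis of the lactone by the magnesium amide (Weinreb amide formation) frees the C5 hydroxyl and prepares C2 for methyl ketone formation; the silyl enol ether and acetal are inert to base.

Step 7
Reactants: 9 hydroxy Weinreb amide
Product: 10 methoxymethyl ether of 9
Conditions: MeOCH2Cl, i-Pr2NEt, CH2Cl2, 0 °C → rt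
Reagents that add atoms: chloromethyl methyl ether COCCl
Why: O-alkylation to the methoxymethyl ether blocks relactonisation and provides the chelating α-alkoxy group needed in step 11.

Step 8
Reactants: 10 methoxymethyl ether of 9
Product: 11 methyl ketone
Conditions: MeMgBr, THF, −20 → 0 °C; H2O
Reagents that add atoms: methylmagnesium bromide C[Mg]Br
Why: Weinreb ketone synthesis, in which the chelated tetrahedral intermediate prevents over-addition; this installs the C2 methyl group while the enone remains masked as its silyl enol ether.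

Step 9
Reactants: 11 methyl ketone
Product: 12 isopropenyl compound
Conditions: Cp2TiMe2, toluene, 65 °C, dark
Reagents that add atoms: dimethyltitanocene C[Ti](C)(C1C=CC=C1)C1C=CC=C1
Why: Petasis methylenation is non-basic, so the epimerisable C1 centre α to the ketone should keep its cis relationship to C7.

Step 10
Reactants: 12 isopropenyl compound
Product: 13 enone aldehyde
Conditions: 1 M aq. HCl, THF, 0 °C → rt
Reagents that add atoms: water O
Why: acid hydrolysis of the silyl enol ether with β-elimination of methanol gives the cyclohex-2-enone (C9=O, C10=C11) and the dimethyl acetal is hydrolysed to the C4 aldehyde, while the methoxymethyl ether, which needs much stronger acid, should survive.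

Step 11
Reactants: 13 enone aldehyde
Product: 14 allylic alcohol (4,5-syn)
Conditions: CH2=CHMgBr (1.2 equiv), MgBr2·OEt2, CH2Cl2, −78 °C; H2O
Reagents that add atoms: vinylmagnesium bromide C=C[Mg]Br
Why: Cram-chelate-controlled Grignard addition; magnesium bridges the aldehyde and C5–OCH2OMe oxygens and vinyl adds anti to the quaternary C6, which should give the 4,5-syn carbinol (trans on the later ring), the aldehyde reacting far faster than the enone at −78 °C.

Step 12
Reactants: 14 allylic alcohol (4,5-syn)
Product: 15 cis-fused bicyclo[5.4.0]undecadienone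
Conditions: second-generation Grubbs catalyst RuCl2(=CHPh)(H2IMes)(PCy3) (10 mol %), toluene, 80 °C
Reagents that add atoms: none
Why: ring-closing metathesis of the isopropenyl and vinyl groups forms the trisubstituted C2=C3 cycloheptene, helped by the cis ring fusion and the gem-dimethyl group; the free allylic hydroxyl and the electron-poor enone alkene are tolerated.

Step 13
Reactants: 15 cis-fused bicyclo[5.4.0]undecadienone
Product: 16 epoxy alcohol
Conditions: VO(acac)2 (5 mol %), t-BuOOH, CH2Cl2, 0 °C → rt
Reagents that add atoms: tert-butyl hydroperoxide CC(C)(C)OO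
Why: hydroxyl-directed vanadium-catalysed epoxidation of the cyclic allylic alcohol delivers oxygen to the C2=C3 face syn to C4–OH, setting C3 and the epoxide configuration at C2, while the enone alkene is inert.

Step 14
Reactants: 16 epoxy alcohol
Product: 17 bis(methoxymethyl) epoxy enone
Conditions: MeOCH2Cl, i-Pr2NEt, CH2Cl2, 0 °C → rt
Reagents that add atoms: chloromethyl methyl ether COCCl
Why: O-alkylation under mild amine base protects C4–OH so that the key step involves no acidic hydroxyl and later leaves C3–OH as the only free secondary alcohol.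

Step 15
Reactants: 17 bis(methoxymethyl) epoxy enone
Product: 19 tricyclic hydroxy enone, via lithium enolate 18 (not isolated)
Conditions: LiN(i-Pr)2 (1.2 equiv), THF, −78 °C; then 0 °C → rt; H2O
Reagents that add atoms: none
Why: Kinetic deprotonation at −78 °C should remove the unhindered α′-proton at C8 of the cyclohex-2-enone and give the cross-conjugated lithium enolate 18, the γ-proton at C1 being a shielded methine that is not abstracted under kinetic control. Carbon C8 of 18 then attacks the tertiary epoxide carbon C2 from the side opposite the C2–O bond (SN2 with inversion), which forms the C2–C8 bond; the closest known reaction type is the Stork epoxynitrile cyclization and the related epoxy-ketone cyclizations, which favour four-membered ring formation even at the more substituted epoxide carbon. The one ring closed is the cyclobutane C1–C2–C8–C7, in a 4-exo-tet mode with the breaking C–O bond exocyclic to the new ring. Of the new stereocentres, C8 and C2 are fixed by the tether (C2 hangs from C1 of the cis-fused ring and reaches C8 from one face only) together with inversion at C2, and C3 keeps the configuration given by the directed epoxidation and emerges as the free C3 hydroxyl cis to the C4 oxygen. The step needs α′- over γ-deprotonation, since a C1 carbanion would open the epoxide by β-elimination; this is secured by the kinetic base, the low temperature and the hindered nature of C1–H. It also needs C- over O-alkylation and 4-exo over 5-endo attack, which are secured because O-alkylation would require a bridgehead enol ether and attack at C3 cannot reach the collinear geometry of epoxide opening.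

Step 16
Reactants: 19 tricyclic hydroxy enone
Product: 20 tertiary allylic alcohol (3,9-diol)
Conditions: MeLi (3 equiv), THF, −78 °C; H2O
Reagents that add atoms: methyllithium [Li]C
Why: 1,2-addition of the organolithium to the non-enolisable C9 ketone (both α-positions are a bridgehead and a vinylic carbon) installs the C9 methyl group, attack being expected from the face remote from the C2 methyl (the C9 configuration is inconsequential).

Step 17
Reactants: 20 tertiary allylic alcohol (3,9-diol)
Product: 21 C3 isovalerate
Conditions: (Me2CHCH2CO)2O, Et3N, DMAP, CH2Cl2, rt → 40 °C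
Reagents that add atoms: 3-methylbutanoic anhydride CC(C)CC(=O)OC(=O)CC(C)C
Why: DMAP-catalysed acylation takes place at the only secondary hydroxyl (C3), the tertiary allylic alcohol being unreactive under these conditions.

Step 18
Reactants: 21 C3 isovalerate
Product: 22 transposed enone (C11=O, C9=C10)
Conditions: pyridinium chlorochromate [C5H5NH][CrO3Cl], NaOAc, 4 Å molecular sieves, CH2Cl2, rt
Reagents that add atoms: pyridinium chlorochromate [O-][Cr](=O)(=O)Cl.c1cc[nH+]cc1
Why: Dauben–Michno oxidative 1,3-transposition; the chromate ester of the tertiary allylic alcohol undergoes a [3,3] shift to C11 and is oxidised there, giving the 9-methyl-9-en-11-one of the target without a free carbocation next to the cyclobutane.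

Step 19
Reactants: 22 transposed enone (C11=O, C9=C10)
Product: 23 4,5-diol
Conditions: Me2BBr, CH2Cl2, −78 °C; then aq. NaHCO3
Reagents that add atoms: none
Why: bromodimethylborane cleaves methoxymethyl ethers at low temperature through boron coordination to the acetal oxygen and should leave the ester, the enone and the cyclobutane untouched.

Step 20
Reactants: 23 4,5-diol
Product: 24 target
Conditions: angelic acid, 2,4,6-trichlorobenzoyl chloride, Et3N, toluene, rt; then 23, DMAP (cat.), 40 °C
Reagents that add atoms: angelic acid C/C=C(/C)C(=O)O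
Why: Yamaguchi esterification through the mixed anhydride should acylate C4–OH selectively, because C5–OH is neopentylic (next to the quaternary C6), and the mixed-anhydride protocol at moderate temperature is the usual way to keep the Z geometry of the angeloyl group.

**Compound list**

1 | 2,2-dimethoxyethanol | OCC(OC)OC | starting material
2 | 3-methylbuta-1,2-diene | CC(C)=C=C | starting material
3 | (S)-1,1-dimethoxy-3,3-dimethylpent-4-en-2-ol | COC(OC)[C@@H](O)C(C)(C)C=C | intermediate
4 | (S)-1,1-dimethoxy-3,3-dimethylpent-4-en-2-yl prop-2-enoate | COC(OC)[C@@H](OC(=O)C=C)C(C)(C)C=C | intermediate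
5 | (S)-6-(dimethoxymethyl)-5,5-dimethyl-5,6-dihydro-2H-pyran-2-one | COC(OC)[C@H]1OC(=O)C=CC1(C)C | intermediate
6 | (E)-4-methoxybut-3-en-2-one | CO/C=C/C(C)=O | starting material
7 | (E)-tert-butyl[(4-methoxybuta-1,3-dien-2-yl)oxy]dimethylsilane | CO/C=C/C(=C)O[Si](C)(C)C(C)(C)C | intermediate
8 | (3S)-6-(tert-butyldimethylsilyloxy)-3-(dimethoxymethyl)-8-methoxy-4,4-dimethyl-3,4,4a,5,8,8a-hexahydro-1H-isochromen-1-one; H-4a and H-8a cis, C4a–C5 bond trans to the 3-substituent, 8-OMe cis to C1 | COC(OC)[C@H]1OC(=O)[C@@H]2[C@H](OC)C=C(O[Si](C)(C)C(C)(C)C)C[C@@H]2C1(C)C | intermediate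
9 | 4-(tert-butyldimethylsilyloxy)-6-[(3S)-3-hydroxy-4,4-dimethoxy-2-methylbutan-2-yl]-N,2-dimethoxy-N-methylcyclohex-3-ene-1-carboxamide (1,2-cis, 1,6-cis) | COC(OC)[C@@H](O)C(C)(C)[C@@H]1[C@H](C(=O)N(C)OC)[C@H](OC)C=C(O[Si](C)(C)C(C)(C)C)C1 | intermediate
10 | 4-(tert-butyldimethylsilyloxy)-6-[(3S)-4,4-dimethoxy-3-(methoxymethoxy)-2-methylbutan-2-yl]-N,2-dimethoxy-N-methylcyclohex-3-ene-1-carboxamide (1,2-cis, 1,6-cis) | COC(OC)[C@@H](OCOC)C(C)(C)[C@@H]1[C@H](C(=O)N(C)OC)[C@H](OC)C=C(O[Si](C)(C)C(C)(C)C)C1 | intermediate
11 | 1-{4-(tert-butyldimethylsilyloxy)-6-[(3S)-4,4-dimethoxy-3-(methoxymethoxy)-2-methylbutan-2-yl]-2-methoxycyclohex-3-en-1-yl}ethan-1-one (1,2-cis, 1,6-cis) | COC(OC)[C@@H](OCOC)C(C)(C)[C@@H]1[C@H](C(C)=O)[C@H](OC)C=C(O[Si](C)(C)C(C)(C)C)C1 | intermediate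
12 | tert-butyl({5-[(3S)-4,4-dimethoxy-3-(methoxymethoxy)-2-methylbutan-2-yl]-3-methoxy-4-(prop-1-en-2-yl)cyclohex-1-en-1-yl}oxy)dimethylsilane (3,4-cis, 4,5-cis) | COC(OC)[C@@H](OCOC)C(C)(C)[C@@H]1[C@H](C(C)=C)[C@H](OC)C=C(O[Si](C)(C)C(C)(C)C)C1 | intermediate
13 | (2S)-2-(methoxymethoxy)-3-methyl-3-[5-oxo-2-(prop-1-en-2-yl)cyclohex-3-en-1-yl]butanal (ring 1,2-cis) | O=C[C@@H](OCOC)C(C)(C)[C@H]1CC(=O)C=C[C@H]1C(C)=C | intermediate
14 | (4S)-4-(methoxymethoxy)-5-methyl-5-[5-oxo-2-(prop-1-en-2-yl)cyclohex-3-en-1-yl]hex-1-en-3-ol (3,4-syn; ring 1,2-cis) | C=C[C@H](O)[C@@H](OCOC)C(C)(C)[C@H]1CC(=O)C=C[C@H]1C(C)=C | intermediate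
15 | 4-hydroxy-5-(methoxymethoxy)-2,6,6-trimethylbicyclo[5.4.0]undeca-2,10-dien-9-one (cis-fused; 4-OH trans to 5-O; 5-O cis to C8) | O[C@@H]1[C@@H](OCOC)C(C)(C)[C@H]2CC(=O)C=C[C@H]2C(C)=C1 | intermediate
16 | 2,3-epoxy-4-hydroxy-5-(methoxymethoxy)-2,6,6-trimethylbicyclo[5.4.0]undec-10-en-9-one (epoxide oxygen cis to 4-OH) | O[C@@H]1[C@@H](OCOC)C(C)(C)[C@H]2CC(=O)C=C[C@H]2[C@]3(C)O[C@H]13 | intermediate
17 | 2,3-epoxy-4,5-bis(methoxymethoxy)-2,6,6-trimethylbicyclo[5.4.0]undec-10-en-9-one | COCO[C@@H]1[C@@H](OCOC)C(C)(C)[C@H]2CC(=O)C=C[C@H]2[C@]3(C)O[C@H]13 | intermediate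
18 | lithium enolate of 17 (C8=C9 enolate; not isolated) | COCO[C@@H]1[C@@H](OCOC)C(C)(C)[C@H]2C=C(O[Li])C=C[C@H]2[C@]3(C)O[C@H]13 | intermediate
19 | 3-hydroxy-4,5-bis(methoxymethoxy)-2,6,6-trimethyltricyclo[5.4.0.0(2,8)]undec-10-en-9-one (3-O and 4-O cis, 5-O trans) | COCO[C@@H]1[C@@H](OCOC)C(C)(C)[C@@H]2[C@H]3C=CC(=O)[C@@H]2[C@@]3(C)[C@@H]1O | intermediate
20 | 4,5-bis(methoxymethoxy)-2,6,6,9-tetramethyltricyclo[5.4.0.0(2,8)]undec-10-ene-3,9-diol (9-OH on the side of the C2 methyl) | COCO[C@@H]1[C@@H](OCOC)C(C)(C)[C@@H]2[C@H]3C=C[C@](C)(O)[C@@H]2[C@@]3(C)[C@@H]1O | intermediate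
21 | 9-hydroxy-4,5-bis(methoxymethoxy)-2,6,6,9-tetramethyltricyclo[5.4.0.0(2,8)]undec-10-en-3-yl 3-methylbutanoate | COCO[C@@H]1[C@@H](OCOC)C(C)(C)[C@@H]2[C@H]3C=C[C@](C)(O)[C@@H]2[C@@]3(C)[C@@H]1OC(=O)CC(C)C | intermediate
22 | 4,5-bis(methoxymethoxy)-2,6,6,9-tetramethyl-11-oxotricyclo[5.4.0.0(2,8)]undec-9-en-3-yl 3-methylbutanoate | COCO[C@@H]1[C@@H](OCOC)C(C)(C)[C@@H]2[C@H]3C(=O)C=C(C)[C@@H]2[C@@]3(C)[C@@H]1OC(=O)CC(C)C | intermediate
23 | 4,5-dihydroxy-2,6,6,9-tetramethyl-11-oxotricyclo[5.4.0.0(2,8)]undec-9-en-3-yl 3-methylbutanoate | O[C@@H]1[C@@H](O)C(C)(C)[C@@H]2[C@H]3C(=O)C=C(C)[C@@H]2[C@@]3(C)[C@@H]1OC(=O)CC(C)C | intermediate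
24 | CNP0151972.1: 5-hydroxy-2,6,6,9-tetramethyl-3-(3-methylbutanoyloxy)-11-oxotricyclo[5.4.0.0(2,8)]undec-9-en-4-yl (Z)-2-methylbut-2-enoate | C/C=C(/C)C(=O)O[C@@H]1[C@@H](O)C(C)(C)[C@@H]2[C@H]3C(=O)C=C(C)[C@@H]2[C@@]3(C)[C@@H]1OC(=O)CC(C)C | target

**Step count and risks**

Total step count: 20. Longest linear sequence: 19 steps (steps 1–3 and 5–20; step 4 prepares the diene).

The three steps most likely to fail:

1. Step 15 (cyclobutane closure). The lithium enolate may open the hindered tertiary epoxide terminus too slowly, so that proton transfer to the γ-position with β-elimination of the epoxide, or base-induced epoxide isomerisation, takes over. The fallback activates the electrophile instead of the nucleophile. It sets out from 17: LiN(i-Pr)2 with Me3SiCl present at −78 °C should give the cross-conjugated trimethylsilyl dienol ether F1. BF3·OEt2 in CH2Cl2 at −78 °C then activates the epoxide so that the enol ether carbon C8 attacks C2 in a Mukaiyama-type epoxide opening, and aqueous work-up removes the silyl group. The route is rejoined at 19.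

2. Step 5 (Diels–Alder reaction). The γ,γ-disubstituted lactone may be too sluggish a dienophile, so that the silyloxy diene decomposes on prolonged heating or the facial selectivity erodes at the temperature needed. The fallback replaces the cycloaddition by an anionic, stepwise annulation. It sets out from 6 and 5: LiN(i-Pr)2 at −78 °C converts 6 into lithium (E)-4-methoxybuta-1,3-dien-2-olate F2. Its CH2 terminus adds to the β-carbon of 5 anti to the dimethoxymethyl group, the resulting lactone enolate closes onto the β-methoxy enone (sequential Michael–Michael addition), and the final enolate is trapped with t-BuMe2SiCl. The route is rejoined at 8 (the configuration at the methoxy-bearing carbon is inconsequential).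

3. Step 20 (angeloylation). The Z-2-methylbut-2-enoyl group may isomerise to the E (tigloyl) isomer during acyl transfer, and the neighbouring C3 ester may migrate to the free C4 hydroxyl before acylation is complete. The fallback builds the Z-alkene on the substrate instead of transferring a preformed angeloyl group. It sets out from 23: carbodiimide coupling with 2-(diphenoxyphosphoryl)propanoic acid at the less hindered C4 hydroxyl should give the phosphonoacetate-type ester F3. A Z-selective Horner–Wadsworth–Emmons reaction with acetaldehyde (NaI, DBU, THF, −78 → 0 °C, Ando conditions) then forms the angelate. The route is rejoined at 24.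

Further compounds
F1 | step 15 | trimethylsilyl dienol ether of 17 (C8=C9–OSiMe3) | COCO[C@@H]1[C@@H](OCOC)C(C)(C)[C@H]2C=C(O[Si](C)(C)C)C=C[C@H]2[C@]3(C)O[C@H]13
F2 | step 5 | lithium (E)-4-methoxybuta-1,3-dien-2-olate | [Li]OC(=C)/C=C/OC
F3 | step 20 | C4 2-(diphenoxyphosphoryl)propanoate of 23 (phosphonate α-carbon as a mixture of epimers) | CC(C(=O)O[C@@H]1[C@@H](O)C(C)(C)[C@@H]2[C@H]3C(=O)C=C(C)[C@@H]2[C@@]3(C)[C@@H]1OC(=O)CC(C)C)P(=O)(Oc1ccccc1)Oc1ccccc1
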